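**Retrosynthetic overview**
- Target 25 ← N-desilylation ← Suzuki–Miyaura coupling of aryl boronate 8 with (E)-iodoalkene 23 ← Takai olefination of ring aldehyde 22, itself from ester 20 by reduction and oxidation.
- Cyclohexene ring ← one-pot [4+2] annulation of the acyclic bromo ester 16 (as its 1,4-dianion) with ethylene sulfate, which forms ring bonds C5–C4 (CH2 to the vinylic carbon) and C6–C1 (CH2 to the quaternary carbon) together. This is the only ring formed; both indole rings are carried in from 5-bromoindole.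
- 16 ← α-methylation ← Rh/BINAP 1,4-addition of 8 to the (2E,4Z)-bromodienoate 13 (sets the aryl-bearing stereocentre) ← but-2-yn-1-ol; 8 ← 5-bromoindole by C3 reverse prenylation, N-silylation and borylation.
- Enabling feature: ring carbons C1 and C4 are 1,4-related and joined on one side only by the C5–C6 ethano bridge. C1 is α to a carboxyl carbon (the later styryl CH), and C4 is the methyl-bearing vinylic carbon held cis to C2 by the C3=C4 bond. Both can therefore be made carbanionic in one chain (ester enolate and Z-alkenyllithium) and clipped by a two-carbon bis-electrophile, while the aryl-bearing C2 next to the enolate controls its face.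

Key step: step 9

Remark: the sense of induction in step 7 is assumed from the usual model for Rh/BINAP 1,4-additions to (E)-enoates (aryl delivered to the α-si face with (S)-BINAP); if it ran the other way, (R)-BINAP would be used.

Abbreviation: Ar = 3-(2-methylbut-3-en-2-yl)-1-[tri(propan-2-yl)silyl]-1H-indol-5-yl; ring locants in names follow cyclohex-3-ene numbering (C1 quaternary, C2 aryl-bearing).

**Step 1**
Reactants: 1 2-methylbut-3-en-2-ol
Product: 3 tert-butyl (2-methylbut-3-en-2-yl) carbonate, via lithium 2-methylbut-3-en-2-olate 2 (not isolated)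
Conditions: n-BuLi, THF, −78 to 0 °C; Boc2O, 0 to 25 °C
Reagents that add atoms: di-tert-butyl dicarbonate, CC(C)(C)OC(=O)OC(=O)OC(C)(C)C
Why: Alkoxycarbonylation of the lithium alkoxide of a tertiary allylic alcohol with Boc2O is a standard carbonate synthesis and leaves the alkene untouched.

**Step 2**
Reactants: 4 5-bromo-1H-indole; 3 tert-butyl (2-methylbut-3-en-2-yl) carbonate
Product: 5 5-bromo-3-(2-methylbut-3-en-2-yl)-1H-indole
Conditions: [Ir(cod)Cl]2 (2.5 mol%), P(OPh)3 (10 mol%), KOt-Bu, Et3B, THF, 25 °C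
Reagents that add atoms: none
Why: Iridium-catalysed allylic substitution (reverse prenylation) attacks the more substituted allyl terminus, and the N-indolyl borate formed with KOt-Bu/Et3B should direct the electrophile to C3, after which the 3H-indole tautomerises to the indole.

**Step 3**
Reactants: 5 5-bromo-3-(2-methylbut-3-en-2-yl)-1H-indole
Product: 7 5-bromo-3-(2-methylbut-3-en-2-yl)-1-[tri(propan-2-yl)silyl]-1H-indole, via N-sodio indolide 6 (not isolated)
Conditions: NaH, THF, 0 °C; i-Pr3SiCl, 0 to 25 °C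
Reagents that add atoms: chlorotri(propan-2-yl)silane, CC(C)[Si](Cl)(C(C)C)C(C)C
Why: N-Silylation of the sodium indolide is routine, and the bulky silyl group masks N–H and shields C2 during the later organolithium steps.

**Step 4**
Reactants: 7 5-bromo-3-(2-methylbut-3-en-2-yl)-1-[tri(propan-2-yl)silyl]-1H-indole
Product: 8 3-(2-methylbut-3-en-2-yl)-5-(4,4,5,5-tetramethyl-1,3,2-dioxaborolan-2-yl)-1-[tri(propan-2-yl)silyl]-1H-indole
Conditions: B2pin2, PdCl2(dppf) (3 mol%), KOAc, 1,4-dioxane, 85 °C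
Reagents that add atoms: bis(pinacolato)diboron, CC1(C)OB(OC1(C)C)B1OC(C)(C)C(C)(C)O1
Why: Miyaura borylation of an aryl bromide tolerates the N-silyl group and the hindered terminal alkene.

**Step 5**
Reactants: 9 but-2-yn-1-ol
Product: 11 (Z)-3-bromobut-2-en-1-ol, via cyclic alkenylalanate 10 (not isolated)
Conditions: NaAlH2(OCH2CH2OMe)2, THF, 0 to 25 °C; NBS, −78 °C
Reagents that add atoms: N-bromosuccinimide, O=C1CCC(=O)N1Br
Why: Hydroxyl-directed trans-hydroalumination of the propargylic alcohol puts aluminium on C3 cis to the CH2O group, and bromodealumination with retention gives the Z bromoalkene.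

**Step 6**
Reactants: 11 (Z)-3-bromobut-2-en-1-ol
Product: 13 tert-butyl (2E,4Z)-5-bromohexa-2,4-dienoate, via (Z)-3-bromobut-2-enal 12 (not isolated)
Conditions: MnO2, Ph3P=CHCO2t-Bu, CH2Cl2, 25 °C
Reagents that add atoms: tert-butyl (triphenyl-λ5-phosphanylidene)acetate, CC(C)(C)OC(=O)C=P(c1ccccc1)(c1ccccc1)c1ccccc1
Why: One-pot allylic oxidation/Wittig olefination traps the labile Z-bromoenal as it forms, and the stabilised ylide gives the 2E alkene while the 4Z bromoalkene is kept.

**Step 7**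
Reactants: 13 tert-butyl (2E,4Z)-5-bromohexa-2,4-dienoate; 8 aryl boronate
Product: 14 tert-butyl (3S,4Z)-5-bromo-3-Ar-hex-4-enoate
Conditions: [Rh(OH)((S)-BINAP)]2 (1.5 mol%), K3PO4, 1,4-dioxane/H2O 10:1, 50 °C
Reagents that add atoms: none
Why: In this Hayashi–Miyaura asymmetric 1,4-addition the aryl species of monovalent rhodium inserts the C2=C3 bond, the fully substituted bromo-bearing C5 should block 1,6-addition, and (S)-BINAP should deliver the aryl group to the C3 face that gives the 3S centre (see the remark).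

**Step 8**
Reactants: 14 tert-butyl (3S,4Z)-5-bromo-3-Ar-hex-4-enoate
Product: 16 tert-butyl (2RS,3S,4Z)-5-bromo-2-methyl-3-Ar-hex-4-enoate, via lithium enolate 15 (not isolated)
Conditions: LiN(i-Pr)2, THF, −78 °C; MeI, −78 to −40 °C
Reagents that add atoms: iodomethane, CI
Why: Kinetic ester enolate alkylation installs the methyl group, and the C2 configuration formed here does not matter because C2 is enolised again in step 9.

**Step 9**
Reactants: 16 tert-butyl (2RS,3S,4Z)-5-bromo-2-methyl-3-Ar-hex-4-enoate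
Product: 20 tert-butyl (1R,2S)-1,4-dimethyl-2-Ar-cyclohex-3-ene-1-carboxylate, via lithium enolate 17 (not isolated), via dilithio alkenyllithium enolate 18 (not isolated), via lithium alkyl sulfate enolate 19 (not isolated)
Conditions: MesLi (1.05 equiv), THF, −78 °C; t-BuLi (2.05 equiv), −78 °C; ethylene sulfate (1.0 equiv), −78 to −40 °C; DMPU, −40 to 25 °C
Reagents that add atoms: ethylene sulfate (1,3,2-dioxathiolane 2,2-dioxide), O=S1(=O)OCCO1
Why: Proposed new method: amine-free deprotonation and Br/Li exchange turn 16 into the 1,4-dianion 18, whose more basic Z-alkenyllithium should open the strained cyclic sulfate at carbon to give 19, after which the enolate carbon displaces the sulfate monoester intramolecularly. The closest known reaction types are the double displacement of 1,2-cyclic sulfates by bis-nucleophiles (malonate cyclopropanation, phospholane synthesis) and the alkylation of dianions at the last-formed site first; the untested part is pairing an alkenyllithium with an ester enolate to build a cyclohexene. The ring closes by a 6-exo-tet alkylation with the enolate double bond outside the ring, and the Z geometry of the alkenyl unit places both reacting ends on the same side. The new quaternary centre C1 should be set by allylic 1,3-strain: the C–H of the aryl-bearing carbon lies in the enolate plane, the tether through the alkenyl carbon fixes attack on that face, and the aryl group sits anti, so the ester ends up trans to the aryl group and cis to nothing but hydrogen (1R,2S). The step is stereoconvergent, because both C2 epimers of 16 and both enolate geometries lead to the same enolate face. The site selectivity it needs (alkenyllithium before enolate, one sulfate per molecule) rests on the reactivity gap between the cyclic sulfate and the sulfate monoanion, which leaves the hindered enolate only its intramolecular partner.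

**Step 10**
Reactants: 20 tert-butyl (1R,2S)-1,4-dimethyl-2-Ar-cyclohex-3-ene-1-carboxylate
Product: 21 [(1R,2S)-1,4-dimethyl-2-Ar-cyclohex-3-en-1-yl]methanol
Conditions: LiAlH4, THF, 0 to 25 °C
Reagents that add atoms: none
Why: Hydride reduction of the ester to the neopentylic alcohol touches neither the alkenes nor the N-silyl indole, and the quaternary centre cannot epimerise.

**Step 11**
Reactants: 21 [(1R,2S)-1,4-dimethyl-2-Ar-cyclohex-3-en-1-yl]methanol
Product: 22 (1R,2S)-1,4-dimethyl-2-Ar-cyclohex-3-ene-1-carbaldehyde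
Conditions: Dess–Martin periodinane, CH2Cl2, 0 to 25 °C
Reagents that add atoms: none
Why: Dess–Martin oxidation gives the aldehyde under mild conditions, and the α-quaternary aldehyde has no enolisable position.

**Step 12**
Reactants: 22 (1R,2S)-1,4-dimethyl-2-Ar-cyclohex-3-ene-1-carbaldehyde
Product: 23 (1R,2R)-1-[(E)-2-iodoethenyl]-1,4-dimethyl-2-Ar-cyclohex-3-ene
Conditions: CrCl2, CHI3, THF/1,4-dioxane, 0 to 25 °C
Reagents that add atoms: iodoform, IC(I)I
Why: Takai olefination with the geminal dichromium reagent from iodoform and divalent chromium should give the E iodoalkene and is tolerant of hindered, non-enolisable aldehydes.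

**Step 13**
Reactants: 23 (E)-iodoalkene; 8 aryl boronate
Product: 24 5-[(E)-2-[(1S,2R)-1,4-dimethyl-2-Ar-cyclohex-3-en-1-yl]ethenyl]-3-(2-methylbut-3-en-2-yl)-1-[tri(propan-2-yl)silyl]-1H-indole
Conditions: Pd(PPh3)4 (5 mol%), K3PO4, THF/H2O, 50 °C
Reagents that add atoms: none
Why: Suzuki–Miyaura coupling of an alkenyl iodide with an aryl boronate proceeds with retention of the E geometry and, unlike a Heck reaction, does not involve the three similar terminal vinyl groups.

**Step 14**
Reactants: 24 bis-N-silyl precursor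
Product: 25 5-[(E)-2-[(1S,2R)-1,4-dimethyl-2-[3-(2-methylbut-3-en-2-yl)-1H-indol-5-yl]cyclohex-3-en-1-yl]ethenyl]-3-(2-methylbut-3-en-2-yl)-1H-indole
Conditions: Bu4NF, THF, 0 to 25 °C
Reagents that add atoms: none
Why: Fluoride-mediated N-desilylation frees both indole N–H groups without touching any alkene or stereocentre.

**Compound list**
1 | 2-methylbut-3-en-2-ol | C=CC(C)(C)O | starting material
2 | lithium 2-methylbut-3-en-2-olate | C=CC(C)(C)O[Li] | intermediate
3 | tert-butyl (2-methylbut-3-en-2-yl) carbonate | C=CC(C)(C)OC(=O)OC(C)(C)C | intermediate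
4 | 5-bromo-1H-indole | Brc1ccc2[nH]ccc2c1 | starting material
5 | 5-bromo-3-(2-methylbut-3-en-2-yl)-1H-indole | C=CC(C)(C)c1c[nH]c2ccc(Br)cc12 | intermediate
6 | N-sodio derivative of 5 | C=CC(C)(C)c1cn([Na])c2ccc(Br)cc12 | intermediate
7 | 5-bromo-3-(2-methylbut-3-en-2-yl)-1-[tri(propan-2-yl)silyl]-1H-indole | C=CC(C)(C)c1cn([Si](C(C)C)(C(C)C)C(C)C)c2ccc(Br)cc12 | intermediate
8 | 3-(2-methylbut-3-en-2-yl)-5-(4,4,5,5-tetramethyl-1,3,2-dioxaborolan-2-yl)-1-[tri(propan-2-yl)silyl]-1H-indole | C=CC(C)(C)c1cn([Si](C(C)C)(C(C)C)C(C)C)c2ccc(B3OC(C)(C)C(C)(C)O3)cc12 | intermediate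
9 | but-2-yn-1-ol | CC#CCO | starting material
10 | sodium cyclic alkenylalanate (five-membered O–Al–C=C–C ring, two 2-methoxyethoxy groups on Al) | CC1=CCO[Al-]1(OCCOC)OCCOC.[Na+] | intermediate
11 | (Z)-3-bromobut-2-en-1-ol | C/C(Br)=C/CO | intermediate
12 | (Z)-3-bromobut-2-enal | C/C(Br)=C/C=O | intermediate
13 | tert-butyl (2E,4Z)-5-bromohexa-2,4-dienoate | C/C(Br)=C/C=C/C(=O)OC(C)(C)C | intermediate
14 | tert-butyl (3S,4Z)-5-bromo-3-Ar-hex-4-enoate | C/C(Br)=C/[C@H](CC(=O)OC(C)(C)C)c1ccc2c(c1)c(C(C)(C)C=C)cn2[Si](C(C)C)(C(C)C)C(C)C | intermediate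
15 | lithium enolate of 14 | C/C(Br)=C/[C@H](C=C(O[Li])OC(C)(C)C)c1ccc2c(c1)c(C(C)(C)C=C)cn2[Si](C(C)C)(C(C)C)C(C)C | intermediate
16 | tert-butyl (2RS,3S,4Z)-5-bromo-2-methyl-3-Ar-hex-4-enoate | C/C(Br)=C/[C@H](C(C)C(=O)OC(C)(C)C)c1ccc2c(c1)c(C(C)(C)C=C)cn2[Si](C(C)C)(C(C)C)C(C)C | intermediate
17 | lithium enolate of 16 | C/C(Br)=C/[C@H](C(C)=C(O[Li])OC(C)(C)C)c1ccc2c(c1)c(C(C)(C)C=C)cn2[Si](C(C)C)(C(C)C)C(C)C | intermediate
18 | dilithio species: lithium enolate of 16 with lithium in place of bromine (Z-alkenyllithium) | C/C([Li])=C/[C@H](C(C)=C(O[Li])OC(C)(C)C)c1ccc2c(c1)c(C(C)(C)C=C)cn2[Si](C(C)C)(C(C)C)C(C)C | intermediate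
19 | lithium enolate carrying a 2-(lithiooxysulfonyloxy)ethyl group on the former alkenyllithium carbon | C/C(CCOS(=O)(=O)O[Li])=C/[C@H](C(C)=C(O[Li])OC(C)(C)C)c1ccc2c(c1)c(C(C)(C)C=C)cn2[Si](C(C)C)(C(C)C)C(C)C | intermediate
20 | tert-butyl (1R,2S)-1,4-dimethyl-2-Ar-cyclohex-3-ene-1-carboxylate | CC(C)(C)OC(=O)[C@]3(C)CCC(C)=C[C@H]3c1ccc2c(c1)c(C(C)(C)C=C)cn2[Si](C(C)C)(C(C)C)C(C)C | intermediate
21 | [(1R,2S)-1,4-dimethyl-2-Ar-cyclohex-3-en-1-yl]methanol | OC[C@]3(C)CCC(C)=C[C@H]3c1ccc2c(c1)c(C(C)(C)C=C)cn2[Si](C(C)C)(C(C)C)C(C)C | intermediate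
22 | (1R,2S)-1,4-dimethyl-2-Ar-cyclohex-3-ene-1-carbaldehyde | O=C[C@]3(C)CCC(C)=C[C@H]3c1ccc2c(c1)c(C(C)(C)C=C)cn2[Si](C(C)C)(C(C)C)C(C)C | intermediate
23 | (1R,2R)-1-[(E)-2-iodoethenyl]-1,4-dimethyl-2-Ar-cyclohex-3-ene | I/C=C/[C@]3(C)CCC(C)=C[C@H]3c1ccc2c(c1)c(C(C)(C)C=C)cn2[Si](C(C)C)(C(C)C)C(C)C | intermediate
24 | 5-[(E)-2-[(1S,2R)-1,4-dimethyl-2-Ar-cyclohex-3-en-1-yl]ethenyl]-3-(2-methylbut-3-en-2-yl)-1-[tri(propan-2-yl)silyl]-1H-indole | C=CC(C)(C)c1cn([Si](C(C)C)(C(C)C)C(C)C)c2ccc(/C=C/[C@]3(C)CCC(C)=C[C@H]3c3ccc4n([Si](C(C)C)(C(C)C)C(C)C)cc(C(C)(C)C=C)c4c3)cc12 | intermediate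
25 | 5-[(E)-2-[(1S,2R)-1,4-dimethyl-2-[3-(2-methylbut-3-en-2-yl)-1H-indol-5-yl]cyclohex-3-en-1-yl]ethenyl]-3-(2-methylbut-3-en-2-yl)-1H-indole | C=CC(C)(C)c1c[nH]c2ccc(/C=C/[C@]3(C)CCC(C)=C[C@H]3c3ccc4[nH]cc(C(C)(C)C=C)c4c3)cc12 | target

**Step count and risks**
Total: 14 steps. Longest linear sequence: 12 steps (steps 1–4, then 7–14, from 2-methylbut-3-en-2-ol).

Steps most likely to fail:

1. Step 9 (proposed new method). The alkenyllithium may attack the cyclic sulfate at sulfur instead of carbon. The enolate may be alkylated intermolecularly by a second sulfate before ring closure. Displacement of the sulfate monoester may be slow enough for the enolate to decompose or for elimination to a diene to take over. The facial preference from allylic 1,3-strain may be weaker than expected.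
 Fallback, with each bond made in a separate known operation: it sets out from 16. The anions 17 and 18 are generated as in step 9, and 18 is treated with ethylene oxide and BF3·OEt2 at −78 °C and then worked up with water. This gives tert-butyl (2RS,3R,4Z)-7-hydroxy-2,5-dimethyl-3-Ar-hept-4-enoate F1. I2, PPh3 and imidazole convert it into tert-butyl (2RS,3R,4Z)-7-iodo-2,5-dimethyl-3-Ar-hept-4-enoate F2. KN(SiMe3)2 in THF at −78 to 0 °C then closes the ring by the same 6-exo-tet enolate alkylation, now with a neutral iodide leaving group, and the route is rejoined at 20.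

2. Step 7. Possible failures are competing 1,6-addition, insertion of rhodium into the C–Br bond, protodeboronation of 8, or insufficient or reversed facial selectivity.
 Fallback, auxiliary control instead of catalyst control: it sets out from 11. The one-pot MnO2 oxidation/Wittig olefination of step 6 is run with (4S)-4-phenyl-3-[(triphenyl-λ5-phosphanylidene)acetyl]-1,3-oxazolidin-2-one and gives (4S)-3-[(2E,4Z)-5-bromohexa-2,4-dienoyl]-4-phenyl-1,3-oxazolidin-2-one F3. Bromide 7 and magnesium in THF give the aryl Grignard reagent ArMgBr F4. With CuBr·SMe2 at −20 °C, F4 should add to the chelated s-cis imide anti to the phenyl group and give (4S)-3-[(3S,4Z)-5-bromo-3-Ar-hex-4-enoyl]-4-phenyl-1,3-oxazolidin-2-one F5. LiOH/H2O2 cleaves the auxiliary to (3S,4Z)-5-bromo-3-Ar-hex-4-enoic acid F6. Boc2O, DMAP and t-BuOH convert the acid into the tert-butyl ester, and the route is rejoined at 14.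

3. Step 12. Addition of the geminal dichromium reagent to the neopentylic aldehyde may be sluggish, the E/Z ratio may erode, or the iodoalkene may be reduced by excess divalent chromium.
 Fallback, alkyne route: it sets out from 22. Dimethyl (1-diazo-2-oxopropyl)phosphonate with K2CO3 in MeOH gives (1R,2S)-1-ethynyl-1,4-dimethyl-2-Ar-cyclohex-3-ene F7. Bu3SnH with PdCl2(PPh3)2 hydrostannates the alkyne, faster than the hindered alkenes, to (1R,2R)-1,4-dimethyl-2-Ar-1-[(E)-2-(tributylstannyl)ethenyl]cyclohex-3-ene F8. Stille coupling of F8 with bromide 7 (Pd(PPh3)4, CuI, CsF, DMF) rejoins the route at 24.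

**Further compounds**
F1 | step 9 | tert-butyl (2RS,3R,4Z)-7-hydroxy-2,5-dimethyl-3-Ar-hept-4-enoate | C/C(CCO)=C/[C@H](C(C)C(=O)OC(C)(C)C)c1ccc2c(c1)c(C(C)(C)C=C)cn2[Si](C(C)C)(C(C)C)C(C)C
F2 | step 9 | tert-butyl (2RS,3R,4Z)-7-iodo-2,5-dimethyl-3-Ar-hept-4-enoate | C/C(CCI)=C/[C@H](C(C)C(=O)OC(C)(C)C)c1ccc2c(c1)c(C(C)(C)C=C)cn2[Si](C(C)C)(C(C)C)C(C)C
F3 | step 7 | (4S)-3-[(2E,4Z)-5-bromohexa-2,4-dienoyl]-4-phenyl-1,3-oxazolidin-2-one | C/C(Br)=C/C=C/C(=O)N1C(=O)OC[C@@H]1c1ccccc1
F4 | step 7 | bromo{3-(2-methylbut-3-en-2-yl)-1-[tri(propan-2-yl)silyl]-1H-indol-5-yl}magnesium | Br[Mg]c1ccc2c(c1)c(C(C)(C)C=C)cn2[Si](C(C)C)(C(C)C)C(C)C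
F5 | step 7 | (4S)-3-[(3S,4Z)-5-bromo-3-Ar-hex-4-enoyl]-4-phenyl-1,3-oxazolidin-2-one | C/C(Br)=C/[C@H](CC(=O)N1C(=O)OC[C@@H]1c1ccccc1)c1ccc2c(c1)c(C(C)(C)C=C)cn2[Si](C(C)C)(C(C)C)C(C)C
F6 | step 7 | (3S,4Z)-5-bromo-3-Ar-hex-4-enoic acid | C/C(Br)=C/[C@H](CC(=O)O)c1ccc2c(c1)c(C(C)(C)C=C)cn2[Si](C(C)C)(C(C)C)C(C)C
F7 | step 12 | (1R,2S)-1-ethynyl-1,4-dimethyl-2-Ar-cyclohex-3-ene | C#C[C@]3(C)CCC(C)=C[C@H]3c1ccc2c(c1)c(C(C)(C)C=C)cn2[Si](C(C)C)(C(C)C)C(C)C
F8 | step 12 | (1R,2R)-1,4-dimethyl-2-Ar-1-[(E)-2-(tributylstannyl)ethenyl]cyclohex-3-ene | CCCC[Sn](CCCC)(CCCC)/C=C/[C@]3(C)CCC(C)=C[C@H]3c1ccc2c(c1)c(C(C)(C)C=C)cn2[Si](C(C)C)(C(C)C)C(C)C
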